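A closed, stirred vessel of constant volume holds free monomer, transfer agent and initiator at one temperature.

free monomer 0.80 M; transfer agent 0.0800 M; initiator 16 mM; time 25 s

    2 initiator → spent initiator A (k1 = 5.9 /M/s)
    monomer in chains → over-reaction product (k2 = 1.7 × 10⁻⁵ /s)
    initiator + monomer in chains → spent initiator B (k3 = 0.65 /M/s)
    living end + transfer agent → dead chain (k4 = 0.085 /M/s)
    free monomer + initiator → living end + monomer in chains (k5 = 0.33 /M/s)
    free monomer + living end → monomer in chains + living end, rate k6*[living end]*[free monomer] (k6 = 1.7 /M/s)

- two of one species on the left: rate k times its square, two consumed each time
- the average divides the monomer in chains by the number of chains begun, living and dead together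
- run time (flask): 25 s

- average number of monomer units in a chain (chains begun, living or dead) at 25 s
- part of the free monomer that has reacted at 25 s

The initiator is charged in a smaller amount than the free monomer or the transfer agent, so its balance comes first; it is the limiting reagent for chains. This reckoning weighs two losses of each initiator. Free monomer turns it into a chain at a rate per initiator of

k_b = 0.264 /s, with free monomer held at its charge.

The pair step takes it at a rate that falls as [initiator] falls, and at the charge this is

k_p = 0.189 /s.

So at the start 58.3 % of the initiator lost begins a chain, and that part rises as [initiator] thins. This reckoning by hand sets aside the step between initiator and monomer in chains. Summing the part over the whole charge gives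

C = [initiator] charged × (k_b/k_p) × ln(1 + k_p/k_b) = 0.0121 M.

This amount, the chains begun from the charge, is the divisor of the average in this reckoning.

This reckoning takes the chains as present after about 1/k_b = 3.79 s, which is shorter than the run, and counts growth from then. Transfer removes living ends at 0.00680 /s per living end, with transfer agent held at its charge, and this loss is taken at the middle of the remaining time:

ln([free monomer] charged/[free monomer]) = 0.405

reacted part = 33.3 %

average = reacted monomer/C = 22.1 units.

The forecast gives 23.5 units and 34 %, with the rest of the initiator “lost mainly to its second-order self-reaction”. Its chains begun stand near 0.0115 M, against 0.0121 M here.

The flask gives 23.7 units and 33.5 % at 25 s. Living end and dead chain there add up to 0.0113 M, which is less than C. With 2.0 M of free monomer, the neighbour flask has a reckoned C of 0.0141 M. Its 40.0 % reacted then gives 56.7 units by that divisor, and the neighbour flask reads 59.0.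

(All constants are made up; what happens was integrated by code.)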